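## Structural features

The target is 4-hydroxy-2-(4-hydroxy-2-methoxyphenyl)-6-methoxy-5-(3-methylbut-2-en-1-yl)-1-benzofuran-3-carbaldehyde (ebenfuran IV). It is a 2-aryl-3-formylbenzofuran: a furan ring (O1, C2, C3, C3a, C7a) fused along C3a–C7a to benzo ring A and joined through the C2–C1' bond to ring B. Ring A carries hydroxyl at C4, prenyl at C5, methoxy at C6 and hydrogen at C7, so with O1 on C7a it has a phloroglucinol-type oxygen pattern with one carbon between two oxygens alkylated. Ring B carries methoxy at C2' and hydroxyl at C4'. There is no stereocentre and no stereogenic double bond, so every selectivity problem is one of regiochemistry or of telling like groups apart. The fragile groups are the C3 aldehyde (hydrogen-bonded to the peri C4 hydroxyl), the prenyl alkene (hydrogenation, acid-induced cyclisation onto the C4 oxygen) and the two phenols on an electron-rich skeleton. The real difficulty is that C3, C5 and C7 are all nucleophilic and four oxygens are of the same kind: formyl must reach C3 only, prenyl C5 only, and only the oxygens on C4 and C4' may end up free. The key step uses the fact that O1–C2=C3–CH=O is a vinylogous formate: O1 is the enol oxygen of the ring B aryl ketone and the formyl carbon is a hydrolysed aminomethylene group, so an α-aryl enaminone with bromine on the future C7a lacks only the O1–C7a bond.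

## Logic of the disconnections

17 ⇒ 16. The S–O bond of a ring B sulfonate is added back onto the C4' oxygen. This phenol must stay masked to the end, because free it would compete in the O-alkylation at C4 and in the copper coupling. The gain is a precursor with a single free phenol. The demand is a cleavage that spares aldehyde and prenyl group, which hydroxide in aqueous methanol meets.

16 ⇒ 14 (through 15). The C5–CH2 bond of the prenyl chain is cut and the C5 unit is reattached, transposed, to the C4 oxygen. A [3,3] shift from that oxygen can only reach C5, since the other ortho carbon is the ring-fusion atom C3a, so the C5/C7 question is settled by the tether. C-prenylation becomes O-alkylation. The demand is that the ether be the 1,1-dimethylallyl isomer and that the shift run under neutral thermal conditions.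

14 ⇒ 13 ⇒ 11 + 12. The alkene is traced back to an alkyne and the tertiary C–O bond is cut. A tertiary allyl ether cannot be made by direct alkylation, whereas the tertiary propargyl ether can. The gain is a phenol plus a commercial C5 chloride. The demands are etherification of a hydrogen-bonded phenol and a hydrogenation that stops at the alkene.

11 ⇒ 9. The methyl group is returned to the C4 oxygen. Ring A then has two equal methyl ethers that come from a cheap symmetrical arene, and their differentiation is postponed until the C3 formyl group is present to direct it. The demand is a chelation-controlled mono-demethylation that leaves the C6 and C2' ethers and the sulfonate alone.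

9 ⇒ 7 (through 8). The O1–C7a bond is cut and the aldehyde is written as its dimethylaminomethylene precursor. This removes the furan ring and the formyl regiochemistry problem together, since the formyl carbon is already bonded to the future C3. The demand is an intramolecular C–O coupling of a neutral vinylogous amide oxygen with an aryl bromide that beats hydrolysis of the enaminone.

7 ⇒ 5 + 6. The C=C bond between C3 and the future formyl carbon is cut. The methylene of 5 is flanked by carbonyl and aryl and is the only acidic position, so condensation with 6 can occur nowhere else. The demand is that the crowded methylene still condenses on heating.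

5 ⇒ 2 + 4. The C3–C3a bond (aryl–CH2) is cut, which splits the molecule into its ring A and ring B halves. The demand is an enolate arylation that uses the C–I bond of 2 and leaves the neighbouring C–Br bond and the sulfonate untouched.

2 ⇒ 1 and 4 ⇒ 3. The C–I bond and the sulfonate S–O bond are removed to reach commercial materials. Iodination must go to the position between bromine and methoxy, which is para to the other methoxy group. The sulfonylation has only one phenol to address.

## Other disconnections considered

Alternative 1: Ring A built on a furan by Danheiser benzannulation.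
- Cut: C7–C7a, C6–C7, C4–C5 and C3a–C4, leaving a trisubstituted furan and a two-carbon alkyne.
- Forward key step: the diazoketone methyl 5-(diazoacetyl)-2-{2-methoxy-4-[(triisopropylsilyl)oxy]phenyl}furan-3-carboxylate A2 is irradiated with the ynol ether 1-methoxy-5-methylhex-4-en-1-yne A3 and then heated. Wolff rearrangement moves the furyl group to the former diazo carbon (C7–C7a) and gives a furylketene. A (2+2) cycloaddition with A3 forms C4–C5 and C6–C7. Ring opening of the cyclobutenone and six-electron electrocyclisation onto the free furan β-carbon form C3a–C4, and tautomerisation should give methyl 4-hydroxy-6-methoxy-2-{2-methoxy-4-[(triisopropylsilyl)oxy]phenyl}-5-(3-methylbut-2-en-1-yl)-1-benzofuran-3-carboxylate A1.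
- In favour: one operation places all four ring A substituents through the connectivity of A3. Prenyl is on C5 by construction, the C4 oxygen emerges free and the C6 oxygen methylated.
- Against: A2 and A3 each need several steps. A3 is an acid- and heat-sensitive ynol ether. The ketene could also add to the prenyl alkene. The C3 ester of A1 must be taken to the aldehyde next to a free phenol.
- Comparison: on ring A structure this alternative is the better one, since it does in one step what steps 6 to 9 do in four. On the formyl group the chosen plan is better, because 9 arrives at the aldehyde oxidation level. Mechanistically a four-event pericyclic cascade must outrun ketene dimerisation, against a single CuI-catalysed coupling. Step economy is expected to be about equal at best, since the saving on ring A is spent on A2, A3 and the ester adjustment; both plans end with one phenol deprotection, which is a point of equality.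

Alternative 2: Lactone-tethered C2–H arylation through a coumestan.
- Cut: the C2–C1' biaryl bond, with the future formyl carbon and the C2' oxygen tied together as an ester.
- Forward key step: Pd(OAc)2/PPh3/K2CO3 acts on the ester 2-bromo-5-[(4-methylbenzenesulfonyl)oxy]phenyl 4,6-dimethoxy-1-benzofuran-3-carboxylate A5. Zerovalent palladium inserts into C–Br, carbonate-assisted metalation takes place at the benzofuran C2–H, and reductive elimination closes the six-membered lactone of 7,9-dimethoxy-6-oxo-6H-[1]benzofuro[3,2-c]chromen-3-yl 4-methylbenzenesulfonate A4.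
- In favour: the tether leaves only C2–H within reach, and that is also the most reactive C–H bond of a benzofuran. No organometallic partner is needed, and the lactone carries the future formyl carbon and C2' oxygen.
- Against: after A4 the lactone must be opened, the freed C2' phenol methylated and the carbonyl brought to the aldehyde level. The hydroxide, alkoxide or hydride reagents that open lactones are likely to attack the sulfonate too, which would make the two ring B oxygens hard to distinguish. The benzofuran acid half of A5 needs its own synthesis.
- Comparison: on ring A the two plans are equal, because the demethylation and prenylation endgame is unchanged. The alternative is better in that the biaryl bond forms without pre-functionalising C2 and A4 is a rigid, robust intermediate. The chosen plan is better on the formyl group and on step economy, by an expected margin of at least three steps.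

Alternative 3: Ring B by Diels–Alder aromatisation on a 2-ethynylbenzofuran.
- Cut: C1'–C2' and C5'–C6' of ring B.
- Forward key step: the dienophile ethyl 2-ethynyl-4,6-dimethoxy-1-benzofuran-3-carboxylate A7 and the ketene-acetal diene 1,1-dimethoxy-3-[(trimethylsilyl)oxy]buta-1,3-diene A8 undergo thermal (4+2) cycloaddition. The nucleophilic diene terminus should bond to the terminal alkyne carbon. Loss of methanol aromatises ring B and desilylation on work-up should give ethyl 2-(4-hydroxy-2-methoxyphenyl)-4,6-dimethoxy-1-benzofuran-3-carboxylate A6.
- In favour: the diene fixes methoxy at C2' and a free hydroxyl at C4' without a protecting group, and no transition metal is needed for the key bonds.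
- Against: the alkyne of A7 is only weakly activated through the C2=C3 bond, so forcing conditions are likely. A8 is moisture-sensitive. A7 needs a multistep synthesis. The free C4' phenol of A6 must be protected before the C4 oxygen can be alkylated selectively, and the ester again needs adjusting.
- Comparison: regiocontrol in ring B is equal to that of the chosen plan, which simply buys ring B in 3. The alternative is better in avoiding the C–I versus C–Br selectivity problem of step 3. The chosen plan is better on step economy and on the formyl oxidation level, and the ring A endgame is the same in both.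

Key step: step 5

Check of the key-step structures: in 7 the bromine is ortho to the carbon bearing the enaminone and meta to both methoxy groups, which maps onto C7a, C4–OMe and C6–OMe of 9, so no correction is needed. The design is kept with bromine (not iodine) at the future C7a and a sulfonate on ring B, because this pair allows the C–I-selective step 3 and survives BCl3 in step 6.

Assumption: 7 is written as its E isomer (dimethylamino group trans to the carbonyl group); the closure in step 5 does not depend on this geometry.

## Route

Step 1
Reactants: 1 1-bromo-3,5-dimethoxybenzene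
Product: 2 1-bromo-2-iodo-3,5-dimethoxybenzene
Conditions: NIS, MeCN, rt, dark
Reagents that add atoms: N-iodosuccinimide, O=C1CCC(=O)N1I
Why: Electrophilic aromatic iodination; the position between bromine and one methoxy group is para to the other methoxy group and less crowded than the position flanked by both, so iodine should enter there, which puts iodine on the future C3a and leaves bromine on the future C7a.

Step 2
Reactants: 3 1-(4-hydroxy-2-methoxyphenyl)ethanone
Product: 4 4-acetyl-3-methoxyphenyl 4-methylbenzenesulfonate
Conditions: TsCl, Et3N, DMAP (cat.), CH2Cl2, 0 °C to rt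
Reagents that add atoms: 4-methylbenzenesulfonyl chloride, Cc1ccc(S(=O)(=O)Cl)cc1
Why: O-Sulfonylation of the only phenol; the aryl sulfonate is expected to tolerate K3PO4, CuI, BCl3, DBU and hydrogenation and is removable at the end by hydroxide.

Step 3
Reactants: 2 1-bromo-2-iodo-3,5-dimethoxybenzene; 4 4-acetyl-3-methoxyphenyl 4-methylbenzenesulfonate
Product: 5 4-[(2-bromo-4,6-dimethoxyphenyl)acetyl]-3-methoxyphenyl 4-methylbenzenesulfonate
Conditions: Pd(OAc)2 (5 mol%), Xantphos (7.5 mol%), K3PO4, toluene, 80 °C; 2 in slight excess
Reagents that add atoms: none
Why: Ketone α-arylation (enolate cross-coupling): zerovalent palladium inserts into C–I much faster than into C–Br or the aryl sulfonate, the potassium enolate of 4 binds, and reductive elimination from the wide-bite-angle Xantphos complex forms the C3–C3a bond. The mild base spares the sulfonate, the bulk of the new aryl group blocks a second arylation, and the slight excess of 2 keeps the catalyst engaged with C–I bonds so that the C–Br bond of 5 is saved for step 5.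

Step 4
Reactants: 5 4-[(2-bromo-4,6-dimethoxyphenyl)acetyl]-3-methoxyphenyl 4-methylbenzenesulfonate; 6 N,N-dimethylformamide dimethyl acetal
Product: 7 4-[(2E)-2-(2-bromo-4,6-dimethoxyphenyl)-3-(dimethylamino)prop-2-enoyl]-3-methoxyphenyl 4-methylbenzenesulfonate
Conditions: DMF-DMA (excess), toluene, 100 °C; evaporate, use crude
Reagents that add atoms: N,N-dimethylformamide dimethyl acetal (6), COC(OC)N(C)C
Why: Aminomethylenation of an active methylene: the methylene between carbonyl and aryl is the only acidic site, it adds to the amide acetal and two molecules of methanol are lost to give the push–pull enaminone. The E geometry is the one expected on steric grounds and is of no consequence later.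

Step 5
Reactants: 7 4-[(2E)-2-(2-bromo-4,6-dimethoxyphenyl)-3-(dimethylamino)prop-2-enoyl]-3-methoxyphenyl 4-methylbenzenesulfonate
Product: 9 4-(3-formyl-4,6-dimethoxy-1-benzofuran-2-yl)-3-methoxyphenyl 4-methylbenzenesulfonate, via iminium bromide 8 (not isolated)
Conditions: CuI (10 mol%), 1,10-phenanthroline (20 mol%), K3PO4, dry DMF, 90 °C; then H2O, aq. NaOAc, rt
Reagents that add atoms: water, O
Why: A phenanthroline-bound monovalent copper centre is expected to add oxidatively to the C–Br bond of 7, giving an aryl trivalent-copper intermediate to which the carbonyl oxygen of the vinylogous amide, five atoms away, binds; C–O reductive elimination then forms O1–C7a and returns monovalent copper. Because the oxygen reacts as a neutral donor, the first product is the 3-(dimethyliminiomethyl)benzofuran salt 8, a Vilsmeier-type iminium ion that water converts into aldehyde 9 and dimethylamine on work-up. The closest known reaction type is the CuI-catalysed intramolecular Ullmann-type O-arylation of enolates of 2-(2-haloaryl) ketones to benzofurans; here the enaminone oxygen takes the place of the enolate oxygen and carries the formyl carbon with it. The one ring formed is the furan, closed in a five-membered mode at an sp2 aryl carbon with the C–Br bond exocyclic to the new ring, the atoms O, C2, C3, C3a and C7a being held close by the enaminone and the arene. No stereocentre is created, and the geometry of 7 is irrelevant because carbonyl and aryl group sit on the same carbon. The selectivity needed is O- over C- or N-arylation and C–Br over C–OTs: the α-carbon is fully substituted, the nitrogen is tertiary, only one oxygen is within reach, and CuI does not activate aryl sulfonates. The mixture is kept anhydrous until coupling is complete, since early hydrolysis would give a formyl ketone with two competing oxygens and a tendency to lose the formyl group.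

Step 6
Reactants: 9 4-(3-formyl-4,6-dimethoxy-1-benzofuran-2-yl)-3-methoxyphenyl 4-methylbenzenesulfonate
Product: 11 4-(3-formyl-4-hydroxy-6-methoxy-1-benzofuran-2-yl)-3-methoxyphenyl 4-methylbenzenesulfonate, via dichloroboryl ether 10 (not isolated)
Conditions: BCl3 (CH2Cl2 solution), CH2Cl2, −78 to 0 °C; then H2O
Reagents that add atoms: none
Why: Chelation-controlled ether cleavage: BCl3 binds the formyl oxygen and reaches the peri C4 methoxy oxygen through a six-membered chelate, and chloride removes that methyl group. The C6 and C2' ethers cannot form such a chelate and the sulfonate is inert to the Lewis acid.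

Step 7
Reactants: 11 4-(3-formyl-4-hydroxy-6-methoxy-1-benzofuran-2-yl)-3-methoxyphenyl 4-methylbenzenesulfonate; 12 3-chloro-3-methylbut-1-yne
Product: 13 4-{3-formyl-6-methoxy-4-[(2-methylbut-3-yn-2-yl)oxy]-1-benzofuran-2-yl}-3-methoxyphenyl 4-methylbenzenesulfonate
Conditions: 12 (excess), DBU, CuCl2·2H2O (cat.), MeCN, 0 °C to rt
Reagents that add atoms: 3-chloro-3-methylbut-1-yne (12), C#CC(C)(C)Cl
Why: CuCl2-catalysed propargylic etherification: a copper acetylide ionises to a highly electrophilic allenylidene-type species that the DBU-generated phenoxide captures at the tertiary carbon, which is why even a hydrogen-bonded phenol should react. The C4 hydroxyl is the only free one.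

Step 8
Reactants: 13 4-{3-formyl-6-methoxy-4-[(2-methylbut-3-yn-2-yl)oxy]-1-benzofuran-2-yl}-3-methoxyphenyl 4-methylbenzenesulfonate
Product: 14 4-{3-formyl-6-methoxy-4-[(2-methylbut-3-en-2-yl)oxy]-1-benzofuran-2-yl}-3-methoxyphenyl 4-methylbenzenesulfonate
Conditions: H2 (1 atm), Pd/CaCO3/Pb(OAc)2, quinoline, EtOAc, rt
Reagents that add atoms: none
Why: Semihydrogenation of a terminal alkyne on lead-poisoned palladium; the poisoned surface and quinoline should stop the reduction at the alkene and leave aldehyde, arene and sulfonate alone. Reducing before heating avoids the chromene that a propargyl aryl ether would give.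

Step 9
Reactants: 14 4-{3-formyl-6-methoxy-4-[(2-methylbut-3-en-2-yl)oxy]-1-benzofuran-2-yl}-3-methoxyphenyl 4-methylbenzenesulfonate
Product: 16 4-[3-formyl-4-hydroxy-6-methoxy-5-(3-methylbut-2-en-1-yl)-1-benzofuran-2-yl]-3-methoxyphenyl 4-methylbenzenesulfonate, via cyclohexadienone 15 (not isolated)
Conditions: N,N-diethylaniline, 130 °C
Reagents that add atoms: none
Why: Aromatic Claisen rearrangement: the [3,3] shift delivers the allyl terminus to C5, the only free ortho carbon (the other is ring-fusion C3a), and the allylic transposition turns the 1,1-dimethylallyl group into prenyl. Dienone 15 tautomerises to phenol 16, so its transient C5 stereocentre is lost, and the basic solvent suppresses acid-induced ionisation of the tertiary ether.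

Step 10
Reactants: 16 4-[3-formyl-4-hydroxy-6-methoxy-5-(3-methylbut-2-en-1-yl)-1-benzofuran-2-yl]-3-methoxyphenyl 4-methylbenzenesulfonate
Product: 17 4-hydroxy-2-(4-hydroxy-2-methoxyphenyl)-6-methoxy-5-(3-methylbut-2-en-1-yl)-1-benzofuran-3-carbaldehyde (ebenfuran IV)
Conditions: KOH, MeOH/H2O, 60 °C; then aq. HCl to pH 4
Reagents that add atoms: none
Why: Alkaline cleavage of an aryl sulfonate by attack of hydroxide at sulfur, releasing the C4' phenoxide. The non-enolisable aldehyde is deactivated by the adjacent C4 phenoxide and the prenyl group is inert to base.

## Compound list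

1 | 1-bromo-3,5-dimethoxybenzene | COc1cc(Br)cc(OC)c1 | starting material
2 | 1-bromo-2-iodo-3,5-dimethoxybenzene | COc1cc(Br)c(I)c(OC)c1 | intermediate
3 | 1-(4-hydroxy-2-methoxyphenyl)ethanone | CC(=O)c1ccc(O)cc1OC | starting material
4 | 4-acetyl-3-methoxyphenyl 4-methylbenzenesulfonate | CC(=O)c1ccc(OS(=O)(=O)c2ccc(C)cc2)cc1OC | intermediate
5 | 4-[(2-bromo-4,6-dimethoxyphenyl)acetyl]-3-methoxyphenyl 4-methylbenzenesulfonate | COc1cc(Br)c(CC(=O)c2ccc(OS(=O)(=O)c3ccc(C)cc3)cc2OC)c(OC)c1 | intermediate
6 | N,N-dimethylformamide dimethyl acetal | COC(OC)N(C)C | starting material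
7 | 4-[(2E)-2-(2-bromo-4,6-dimethoxyphenyl)-3-(dimethylamino)prop-2-enoyl]-3-methoxyphenyl 4-methylbenzenesulfonate | CN(C)/C=C(\c1c(Br)cc(OC)cc1OC)C(=O)c1ccc(OS(=O)(=O)c2ccc(C)cc2)cc1OC | intermediate
8 | N-{[4,6-dimethoxy-2-(2-methoxy-4-{[(4-methylphenyl)sulfonyl]oxy}phenyl)-1-benzofuran-3-yl]methylidene}-N-methylmethanaminium bromide | C[N+](C)=Cc1c(-c2ccc(OS(=O)(=O)c3ccc(C)cc3)cc2OC)oc2cc(OC)cc(OC)c12.[Br-] | intermediate (not isolated)
9 | 4-(3-formyl-4,6-dimethoxy-1-benzofuran-2-yl)-3-methoxyphenyl 4-methylbenzenesulfonate | O=Cc1c(-c2ccc(OS(=O)(=O)c3ccc(C)cc3)cc2OC)oc2cc(OC)cc(OC)c12 | intermediate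
10 | 4-{4-[(dichloroboranyl)oxy]-3-formyl-6-methoxy-1-benzofuran-2-yl}-3-methoxyphenyl 4-methylbenzenesulfonate | O=Cc1c(-c2ccc(OS(=O)(=O)c3ccc(C)cc3)cc2OC)oc2cc(OC)cc(OB(Cl)Cl)c12 | intermediate (not isolated)
11 | 4-(3-formyl-4-hydroxy-6-methoxy-1-benzofuran-2-yl)-3-methoxyphenyl 4-methylbenzenesulfonate | O=Cc1c(-c2ccc(OS(=O)(=O)c3ccc(C)cc3)cc2OC)oc2cc(OC)cc(O)c12 | intermediate
12 | 3-chloro-3-methylbut-1-yne | C#CC(C)(C)Cl | starting material
13 | 4-{3-formyl-6-methoxy-4-[(2-methylbut-3-yn-2-yl)oxy]-1-benzofuran-2-yl}-3-methoxyphenyl 4-methylbenzenesulfonate | O=Cc1c(-c2ccc(OS(=O)(=O)c3ccc(C)cc3)cc2OC)oc2cc(OC)cc(OC(C)(C)C#C)c12 | intermediate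
14 | 4-{3-formyl-6-methoxy-4-[(2-methylbut-3-en-2-yl)oxy]-1-benzofuran-2-yl}-3-methoxyphenyl 4-methylbenzenesulfonate | O=Cc1c(-c2ccc(OS(=O)(=O)c3ccc(C)cc3)cc2OC)oc2cc(OC)cc(OC(C)(C)C=C)c12 | intermediate
15 | 4-[3-formyl-6-methoxy-5-(3-methylbut-2-en-1-yl)-4-oxo-4,5-dihydro-1-benzofuran-2-yl]-3-methoxyphenyl 4-methylbenzenesulfonate (racemic at C5) | O=Cc1c(-c2ccc(OS(=O)(=O)c3ccc(C)cc3)cc2OC)oc2C=C(OC)C(CC=C(C)C)C(=O)c12 | intermediate (not isolated)
16 | 4-[3-formyl-4-hydroxy-6-methoxy-5-(3-methylbut-2-en-1-yl)-1-benzofuran-2-yl]-3-methoxyphenyl 4-methylbenzenesulfonate | O=Cc1c(-c2ccc(OS(=O)(=O)c3ccc(C)cc3)cc2OC)oc2cc(OC)c(CC=C(C)C)c(O)c12 | intermediate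
17 | 4-hydroxy-2-(4-hydroxy-2-methoxyphenyl)-6-methoxy-5-(3-methylbut-2-en-1-yl)-1-benzofuran-3-carbaldehyde (ebenfuran IV) | COc1cc(O)ccc1-c1oc2cc(OC)c(CC=C(C)C)c(O)c2c1C=O | target

## Step count and least certain steps

Total step count: 10. Longest linear sequence: 9 steps (from 1 through steps 1 and 3 to 10, or equally from 3 through steps 2 to 10).

Step 5 (key step). The most likely failure is hydrolysis of the enaminone before the coupling, followed by loss of the formyl carbon, so that the ring closes without the C3 substituent. A second risk is slow oxidative addition at the crowded C–Br bond, since a neutral oxygen is a weaker partner for copper than an enolate. The fallback sets out from 5 and comes back at 9. Under CuI/K3PO4 in DMF at about 100 °C the potassium enolate of 5 should undergo the well-established O-arylation to give 4-(4,6-dimethoxy-1-benzofuran-2-yl)-3-methoxyphenyl 4-methylbenzenesulfonate F1. Vilsmeier–Haack formylation (POCl3, DMF) at the enol-ether carbon C3 would then give N-{[4,6-dimethoxy-2-(2-methoxy-4-{[(4-methylphenyl)sulfonyl]oxy}phenyl)-1-benzofuran-3-yl]methylidene}-N-methylmethanaminium chloride F2, which aqueous NaOAc hydrolyses to 9. This is only the fallback because C7 of the electron-rich ring A may compete with C3 for the electrophile.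

Step 3. Two processes threaten it: insertion of zerovalent palladium into the remaining C–Br bond of the product enolate, which would close the furan early without the formyl carbon, and sluggish coupling of the di-ortho-substituted iodide leading to reductive loss of iodine. The fallback sets out from 2 and 4 and comes back at 7, bypassing 5 and step 4.
- Iodine–magnesium exchange of 2 with iPrMgCl·LiCl in THF at −40 °C gives (2-bromo-4,6-dimethoxyphenyl)magnesium chloride F3, which is trapped cold with DMF to give 2-bromo-4,6-dimethoxybenzaldehyde F4.
- Claisen–Schmidt condensation of F4 with 4 (Ba(OH)2·8H2O, MeOH, rt) gives the chalcone 4-[(2E)-3-(2-bromo-4,6-dimethoxyphenyl)prop-2-enoyl]-3-methoxyphenyl 4-methylbenzenesulfonate F5.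
- Oxidative 1,2-aryl shift with the trivalent iodine reagent PhI(OAc)2 in acidified methanol/trimethyl orthoformate moves the electron-rich ring A aryl group to the α-carbon and gives 4-[2-(2-bromo-4,6-dimethoxyphenyl)-3,3-dimethoxypropanoyl]-3-methoxyphenyl 4-methylbenzenesulfonate F6.
- Dimethylamine in THF/MeOH at 60 °C converts the keto acetal F6 into 7 by elimination of methanol and addition–elimination.

Step 7. The hydrogen bond to the formyl group and the peri crowding may make O-alkylation of 11 slow enough that the reactive propargyl species decomposes first. The fallback sets out from 11 and comes back at 14, bypassing 13 and step 8. Tsuji–Trost O-allylation with tert-butyl 2-methylbut-3-en-2-yl carbonate and Pd(PPh3)4 (cat.) in THF at 0 °C should attack the π-allyl complex at its more substituted end and give 14 directly. It is not the first choice because, with an acidic phenoxide, the tertiary ether can re-ionise on palladium and drift to the linear prenyl ether, which would rearrange to the wrong C5 isomer. It makes no new compound.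

Step 9. The tertiary allyl–oxygen bond may ionise with loss of isoprene, returning 11, and traces of acid could cyclise the ortho-prenyl phenol onto its alkene. The fallback sets out from 11 and comes back at 16. Allylation with allyl bromide and K2CO3 in DMF gives 4-[3-formyl-6-methoxy-4-(prop-2-en-1-yloxy)-1-benzofuran-2-yl]-3-methoxyphenyl 4-methylbenzenesulfonate F7, a primary ether that cannot ionise in this way. Aromatic Claisen rearrangement in N,N-diethylaniline at about 190 °C gives 4-[3-formyl-4-hydroxy-6-methoxy-5-(prop-2-en-1-yl)-1-benzofuran-2-yl]-3-methoxyphenyl 4-methylbenzenesulfonate F8. Cross-metathesis of F8 with 2-methylbut-2-ene and the second-generation Grubbs catalyst RuCl2(=CHPh)(PCy3)(H2IMes) in CH2Cl2 at 40 °C then gives 16.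

## Further compounds

F1 | step 5 | 4-(4,6-dimethoxy-1-benzofuran-2-yl)-3-methoxyphenyl 4-methylbenzenesulfonate | COc1cc(OC)c2cc(-c3ccc(OS(=O)(=O)c4ccc(C)cc4)cc3OC)oc2c1
F2 | step 5 | N-{[4,6-dimethoxy-2-(2-methoxy-4-{[(4-methylphenyl)sulfonyl]oxy}phenyl)-1-benzofuran-3-yl]methylidene}-N-methylmethanaminium chloride | C[N+](C)=Cc1c(-c2ccc(OS(=O)(=O)c3ccc(C)cc3)cc2OC)oc2cc(OC)cc(OC)c12.[Cl-]
F3 | step 3 | (2-bromo-4,6-dimethoxyphenyl)magnesium chloride | COc1cc(Br)c([Mg]Cl)c(OC)c1
F4 | step 3 | 2-bromo-4,6-dimethoxybenzaldehyde | COc1cc(Br)c(C=O)c(OC)c1
F5 | step 3 | 4-[(2E)-3-(2-bromo-4,6-dimethoxyphenyl)prop-2-enoyl]-3-methoxyphenyl 4-methylbenzenesulfonate | COc1cc(Br)c(/C=C/C(=O)c2ccc(OS(=O)(=O)c3ccc(C)cc3)cc2OC)c(OC)c1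
F6 | step 3 | 4-[2-(2-bromo-4,6-dimethoxyphenyl)-3,3-dimethoxypropanoyl]-3-methoxyphenyl 4-methylbenzenesulfonate (racemic) | COc1cc(Br)c(C(C(OC)OC)C(=O)c2ccc(OS(=O)(=O)c3ccc(C)cc3)cc2OC)c(OC)c1
F0 | step 7 | none | none
F7 | step 9 | 4-[3-formyl-6-methoxy-4-(prop-2-en-1-yloxy)-1-benzofuran-2-yl]-3-methoxyphenyl 4-methylbenzenesulfonate | O=Cc1c(-c2ccc(OS(=O)(=O)c3ccc(C)cc3)cc2OC)oc2cc(OC)cc(OCC=C)c12
F8 | step 9 | 4-[3-formyl-4-hydroxy-6-methoxy-5-(prop-2-en-1-yl)-1-benzofuran-2-yl]-3-methoxyphenyl 4-methylbenzenesulfonate | O=Cc1c(-c2ccc(OS(=O)(=O)c3ccc(C)cc3)cc2OC)oc2cc(OC)c(CC=C)c(O)c12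
A1 | alternative 1 | methyl 4-hydroxy-6-methoxy-2-{2-methoxy-4-[(triisopropylsilyl)oxy]phenyl}-5-(3-methylbut-2-en-1-yl)-1-benzofuran-3-carboxylate | COC(=O)c1c(-c2ccc(O[Si](C(C)C)(C(C)C)C(C)C)cc2OC)oc2cc(OC)c(CC=C(C)C)c(O)c12
A2 | alternative 1 | methyl 5-(diazoacetyl)-2-{2-methoxy-4-[(triisopropylsilyl)oxy]phenyl}furan-3-carboxylate | COC(=O)c1cc(C(=O)C=[N+]=[N-])oc1-c1ccc(O[Si](C(C)C)(C(C)C)C(C)C)cc1OC
A3 | alternative 1 | 1-methoxy-5-methylhex-4-en-1-yne | COC#CCC=C(C)C
A4 | alternative 2 | 7,9-dimethoxy-6-oxo-6H-[1]benzofuro[3,2-c]chromen-3-yl 4-methylbenzenesulfonate | COc1cc(OC)c2c3c(oc2c1)-c1ccc(OS(=O)(=O)c2ccc(C)cc2)cc1OC3=O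
A5 | alternative 2 | 2-bromo-5-[(4-methylbenzenesulfonyl)oxy]phenyl 4,6-dimethoxy-1-benzofuran-3-carboxylate | COc1cc(OC)c2c(C(=O)Oc3cc(OS(=O)(=O)c4ccc(C)cc4)ccc3Br)coc2c1
A6 | alternative 3 | ethyl 2-(4-hydroxy-2-methoxyphenyl)-4,6-dimethoxy-1-benzofuran-3-carboxylate | CCOC(=O)c1c(-c2ccc(O)cc2OC)oc2cc(OC)cc(OC)c12
A7 | alternative 3 | ethyl 2-ethynyl-4,6-dimethoxy-1-benzofuran-3-carboxylate | CCOC(=O)c1c(C#C)oc2cc(OC)cc(OC)c12
A8 | alternative 3 | 1,1-dimethoxy-3-[(trimethylsilyl)oxy]buta-1,3-diene | COC(OC)=CC(=C)O[Si](C)(C)C
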